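## The problem

The target is a 1,1-diaryl-3-arylpropane in which four benzene rings are joined only through sp3 carbons. The methine carbon C* carries ring A (4-hydroxyphenyl), ring B (a 4,6-dihydroxy-1,3-phenylene unit) and a two-carbon tether to ring C (4-hydroxy-2-methoxyphenyl). The other carbon substituent of ring B is a 3-oxopropyl arm that ends in ring D (a 4-hydroxyphenyl ketone). C* is the only stereocentre and has the (R) configuration; nothing else in the molecule can relay chirality to it, so a catalyst has to set it. As a diarylmethine it is hard to set directly, because rings A and B are both para-oxygenated benzene rings that differ only in their ortho substituents. The five phenols sit on electron-rich, oxidisable rings and must stay masked until the last step. The enolisable aryl ketone must be kept apart from any other carbonyl used to build the chain. Once both aryl groups are on C*, its hydrogen is doubly benzylic and open to hydride abstraction and to strong base. The enabling feature is that ring A carries only hydrogen and one hydroxyl para to C*. Its C1 and C2 can therefore come from a terminal ethynyl group on C*, and its C3 to C6, with the oxygen on C4, from a 2-silyloxybutadiene. C* then becomes a propargylic carbon with three very different substituents (alkynyl, aryl, alkyl).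

## Retrosynthesis

**18 to 17.** The four benzyl–oxygen bonds of tetrabenzyl ether 17 are cut last. Benzyl ethers are chosen because they should survive hydroxide, trifluoroacetic acid at 0 °C, palladium at 100 °C, fluoride and one equivalent of quinone oxidant, and all leave in one neutral step. The ring D ketone is left free, since para-oxygenated aryl ketones normally survive hydrogenolysis over Pd/C at 1 atm; this saves a ketal and its removal.

**17 to 15.** Ring A is taken back to its dihydro form, the 4-(trimethylsilyloxy)cyclohexa-1,4-dienyl compound 15, by way of aryl silyl ether 16. This costs only two hydrogens and a silyl group, and 15 is the direct product of a cycloaddition. The forward reaction needs an oxidant that takes hydride from the ring CH2 groups and not from C*.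

**15 to 13 and 14.** Two ring bonds of ring A are cut: C1–C6 and C2–C3. This gives terminal alkyne 13 and 2-(trimethylsilyloxy)buta-1,3-diene 14. The neighbouring cut, the C*–ring A bond, would bring back the problem of telling two similar aryl groups apart. The ring construction removes six carbons and leaves a propargylic stereocentre. The forward reaction must place the oxygen para to C* and must be neutral, so that the propargylic hydrogen does not move.

**13 to 12, then 12 to 8 and 11.** The C–Si bond of silyl alkyne 12 is restored first. The bond between ring B and the first CH2 of the ketone arm is then cut, giving aryl bromide 8 and allylic alcohol 11. A Heck reaction with a secondary allylic alcohol delivers the saturated ketone directly. Placing this cut after the removal of the ring C carbonyl means the two aryl ketones never coexist, so no ketal is needed. Alcohol 11 comes from aldehyde 9 and vinylmagnesium bromide 10; it can be racemic because its carbinol carbon ends as the ketone.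

**8 to 7.** The benzylic CH2 next to ring C is traced to a carbonyl, giving β-alkynyl ketone 7. This carbonyl is what makes the stereocentre accessible by conjugate addition. It is the only ketone present at that stage and is conjugated to the electron-rich ring C, so ionic hydrogenation can remove it. The bromine on ring B also helps: the one free ortho position where a benzylic cation could close an indane is meta to both ether oxygens and flanked by bromine.

**7 to 5 and 6.** The C*–C(sp) bond is cut, giving chalcone 5 and (triisopropylsilyl)acetylene 6. This is the stereo-defining disconnection. The reverse polarity, adding ring B to an enynone, would face 1,4- against 1,6-addition. The forward reaction asks for catalyst control of the enone face.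

**5 to 2 and 4.** The enone double bond is cut to aldehyde 2 and methyl ketone 4, each one benzylation away from commercial phenols 1 and 3. The ring C tether and the ring B core are thus joined in a single condensation.

## Roads not taken

Alternative 1: The cut is made inside a temporary five-membered ring. Aldehyde A1, a ring B benzaldehyde with a 1-(4-benzyloxyphenyl)vinyl group ortho to the formyl group, would be cyclised with [Rh(cod)2]BF4 and a chiral BINAP ligand. The aldehyde C–H adds across the 1,1-disubstituted alkene and gives 3-arylindanone A2 with C* as C3. A Baeyer–Villiger oxidation would then insert oxygen to give dihydrocoumarin A3, whose lactone carbonyl must be extended to the ring C tether. Its merits are real: the diarylmethine is set in one atom-economical step, ring A is aromatic from the start, and no oxidation is ever run next to a sensitive C*–H. In this respect it is better than the chosen plan, which must aromatise ring A beside C*. Its weak points lie around the key step. A1 is a pentasubstituted arene whose vinyl and formyl groups must be placed ortho to each other on a ring that already carries the ketal arm. The acyl carbon sits where ring B needs oxygen, so a peracid has to be used on a molecule full of electron-rich rings. After A3, ring C still has to be attached through lactol formation, aryl-metal addition and a benzylic deoxygenation. The chosen plan sets against this that the complete ring C tether is in place before the stereocentre is made, and that nothing has to be inserted or excised on ring B afterwards.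

Alternative 2: The stereocentre would come from desymmetrisation. 3,3-Bis(4-benzyloxyphenyl)propanoic acid A4 has two enantiotopic aryl rings. Pd(OAc)2 with a mono-N-protected amino acid ligand and PhI(OAc)2 would oxidise one ortho C–H and close lactone A5, with C* as C4. This is the shortest road to the stereocentre: A4 is symmetric and trivial to make, and the step installs the ortho oxygen of ring B at the same time. On step count to C* it beats the chosen plan. The weaknesses are three. Enantioselective C–H lactonisation is better founded for five-membered lactones from diarylacetic acids than for six-membered ones from 3,3-diarylpropanoic acids. The hypervalent iodine oxidant meets two electron-rich benzyloxyarenes. Most seriously, A5 lacks the ketone arm, so a late electrophilic substitution would have to choose one position of ring B over its other free position and over the ortho positions of ring A, which is an equally activated benzyloxyarene. The ring C tether would also still have to be grown from the lactone. The chosen plan answers the regiochemical problem by carrying a bromine at the arm position from the first step.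

Alternative 3: Two bonds at the stereogenic end would be made at once. The alkenyllithium from (E)-alkenyl bromide A6 (ring B with the ketal arm) and benzylic boronic ester A7 (ring C) form a boron ate complex. With aryl triflate A8, Pd(OAc)2 and a chiral MandyPhos ligand, the benzyl group migrates from boron to the adjacent carbon while ring A is delivered to C*, giving boronate A9. This is the most convergent of all the plans, since three fragments are joined and C* is set in one step with ring A intact; the chosen plan is longer in linear terms. Against it stand several points. A6 itself needs the full ring B arm, a ketal and a stereodefined bromoalkene. Conjunctive couplings of β-aryl alkenyl ate complexes with a migrating benzyl group are at the edge of the known scope. The step also creates a second stereocentre at the boron-bearing carbon that the target does not contain, so a protodeboronation of a hindered secondary boronate must follow. The chosen plan creates one stereocentre and nothing traceless, and every one of its steps runs on a simpler substrate with close precedent.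

Key step: step 9

Assumption: (S)-DTBM-SEGPHOS is taken to deliver the alkynyl group to the Si face of C-β of chalcone 5 (which gives the (S) descriptor in 7); if the sense of induction is the opposite, the (R)-ligand is used and nothing else changes.

## Route

Step 1
Reactants: 1 5-bromo-2,4-dihydroxybenzaldehyde
Product: 2 2,4-bis(benzyloxy)-5-bromobenzaldehyde
Conditions: BnBr (2.5 equiv), K2CO3 (3 equiv), DMF, 60 °C
Reagents that add atoms: benzyl bromide, BrCc1ccccc1
Why: Williamson ether synthesis; the hydrogen-bonded 2-hydroxyl reacts more slowly but should be driven to completion by excess bromide and gentle heating.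

Step 2
Reactants: 3 1-(4-hydroxy-2-methoxyphenyl)ethanone
Product: 4 1-[4-(benzyloxy)-2-methoxyphenyl]ethanone
Conditions: BnBr (1.2 equiv), K2CO3 (2 equiv), acetone, reflux
Reagents that add atoms: benzyl bromide, BrCc1ccccc1
Why: Williamson ether synthesis on the only free phenol.

Step 3
Reactants: 2 2,4-bis(benzyloxy)-5-bromobenzaldehyde; 4 1-[4-(benzyloxy)-2-methoxyphenyl]ethanone
Product: 5 (E)-1-[4-(benzyloxy)-2-methoxyphenyl]-3-[2,4-bis(benzyloxy)-5-bromophenyl]prop-2-en-1-one
Conditions: KOH (aq, 3 equiv), EtOH/THF, rt
Reagents that add atoms: none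
Why: Claisen–Schmidt condensation; aldehyde 2 cannot enolise, and dehydration of the aldol under thermodynamic control should give the (E)-chalcone.

Step 4
Reactants: 5 (E)-1-[4-(benzyloxy)-2-methoxyphenyl]-3-[2,4-bis(benzyloxy)-5-bromophenyl]prop-2-en-1-one; 6 (triisopropylsilyl)acetylene
Product: 7 (S)-1-[4-(benzyloxy)-2-methoxyphenyl]-3-[2,4-bis(benzyloxy)-5-bromophenyl]-5-(triisopropylsilyl)pent-4-yn-1-one
Conditions: [Rh(OAc)(C2H4)2]2 (2.5 mol %), (S)-DTBM-SEGPHOS (6 mol %), 6 (2 equiv), 1,4-dioxane, 80 °C
Reagents that add atoms: none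
Why: Rhodium-catalysed asymmetric conjugate alkynylation of an enone: a monovalent rhodium acetylide adds 1,4 and the oxa-π-allyl rhodium is protonated by the next alkyne; the bulky silyl group and phosphine aryl groups suppress alkyne dimerisation, and the ligand sets C* by Si-face delivery.

Step 5
Reactants: 7 (S)-1-[4-(benzyloxy)-2-methoxyphenyl]-3-[2,4-bis(benzyloxy)-5-bromophenyl]-5-(triisopropylsilyl)pent-4-yn-1-one
Product: 8 (S)-{3-[2,4-bis(benzyloxy)-5-bromophenyl]-5-[4-(benzyloxy)-2-methoxyphenyl]pent-1-yn-1-yl}triisopropylsilane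
Conditions: Et3SiH (4 equiv), CF3CO2H (10 equiv), CH2Cl2, 0 °C to rt
Reagents that add atoms: none
Why: Ionic hydrogenation of an aryl ketone: protonation, hydride transfer, ionisation to a benzylic cation stabilised by the 2,4-dioxygenated ring C and a second hydride transfer; C* lies two carbons away and is not involved, and closure to an indane is disfavoured because the free ortho position of ring B is meta to both ether oxygens and next to bromine.

Step 6
Reactants: 9 4-(benzyloxy)benzaldehyde; 10 vinylmagnesium bromide
Product: 11 1-[4-(benzyloxy)phenyl]prop-2-en-1-ol (racemic)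
Conditions: THF, 0 °C; aq NH4Cl
Reagents that add atoms: none
Why: Grignard 1,2-addition to an aldehyde; the new carbinol centre is left racemic because it becomes the ketone carbon in step 7.

Step 7
Reactants: 8 (S)-{3-[2,4-bis(benzyloxy)-5-bromophenyl]-5-[4-(benzyloxy)-2-methoxyphenyl]pent-1-yn-1-yl}triisopropylsilane; 11 1-[4-(benzyloxy)phenyl]prop-2-en-1-ol
Product: 12 (S)-1-[4-(benzyloxy)phenyl]-3-{2,4-bis(benzyloxy)-5-[5-(4-(benzyloxy)-2-methoxyphenyl)-1-(triisopropylsilyl)pent-1-yn-3-yl]phenyl}propan-1-one
Conditions: Pd(OAc)2 (5 mol %), P(o-tol)3 (10 mol %), NaHCO3 (2.5 equiv), n-Bu4NCl (1 equiv), 11 (1.5 equiv), DMF, 100 °C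
Reagents that add atoms: none
Why: Heck reaction of an aryl bromide with a secondary allylic alcohol: the aryl group adds to the terminal alkene carbon, and β-hydride elimination towards the carbinol gives an enol that tautomerises to the saturated ketone; the hindered silyl alkyne should not insert, and hydrogencarbonate is too weak a base to touch the C*–H bond.

Step 8
Reactants: 12 (S)-1-[4-(benzyloxy)phenyl]-3-{2,4-bis(benzyloxy)-5-[5-(4-(benzyloxy)-2-methoxyphenyl)-1-(triisopropylsilyl)pent-1-yn-3-yl]phenyl}propan-1-one
Product: 13 (R)-1-[4-(benzyloxy)phenyl]-3-{2,4-bis(benzyloxy)-5-[5-(4-(benzyloxy)-2-methoxyphenyl)pent-1-yn-3-yl]phenyl}propan-1-one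
Conditions: TBAF (1.2 equiv), THF, 0 °C to rt
Reagents that add atoms: none
Why: Fluoride-induced protodesilylation of an alkynylsilane; low temperature and short contact should prevent propargyl-to-allene isomerisation, and the descriptor changes from (S) to (R) only because the priority of the alkynyl group falls.

Step 9
Reactants: 13 (R)-1-[4-(benzyloxy)phenyl]-3-{2,4-bis(benzyloxy)-5-[5-(4-(benzyloxy)-2-methoxyphenyl)pent-1-yn-3-yl]phenyl}propan-1-one; 14 2-(trimethylsilyloxy)buta-1,3-diene
Product: 15 (R)-1-[4-(benzyloxy)phenyl]-3-{2,4-bis(benzyloxy)-5-[3-(4-(benzyloxy)-2-methoxyphenyl)-1-(4-(trimethylsilyloxy)cyclohexa-1,4-dien-1-yl)propyl]phenyl}propan-1-one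
Conditions: CoBr2(dppe) (10 mol %), Zn powder (20 mol %), ZnI2 (20 mol %), 14 (2 equiv), CH2Cl2, rt; filtration through a short pad, used crude
Reagents that add atoms: none
Why: Zinc reduces CoBr2(dppe) from divalent to monovalent cobalt and ZnI2 removes halide to free coordination sites. The monovalent cobalt binds the s-cis diene 14 and the terminal alkyne of 13, couples them oxidatively to a trivalent cobaltacycle and releases the 1,4-cyclohexadiene by reductive elimination. Ring A thus closes by a metal-templated intermolecular [4+2] annulation that forms its C1–C6 and C2–C3 bonds, the alkyne CH joining the diene terminus next to the silyloxy carbon. The closest known reaction is the cobalt-catalysed neutral Diels–Alder reaction of unactivated terminal alkynes with 2-substituted butadienes, 2-silyloxybutadiene included, which a thermal Diels–Alder reaction cannot match. No stereocentre is formed; C* is a spectator, and since the medium contains no base the propargylic hydrogen should stay in place and no allene should form. The selectivity needed is 1,4 over 1,3 placement of the silyloxy carbon; the dppe ligand makes the alkyne substituent and the diene substituent avoid each other in the cobaltacycle, and the large branched group on C* reinforces this. Excess diene should hold back alkyne cyclotrimerisation. The aryl ketone and benzyl ethers bind the soft cobalt centre only weakly and are not reduced by zinc dust without a proton source.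

Step 10
Reactants: 15 (R)-1-[4-(benzyloxy)phenyl]-3-{2,4-bis(benzyloxy)-5-[3-(4-(benzyloxy)-2-methoxyphenyl)-1-(4-(trimethylsilyloxy)cyclohexa-1,4-dien-1-yl)propyl]phenyl}propan-1-one
Product: 17 (R)-1-[4-(benzyloxy)phenyl]-3-{2,4-bis(benzyloxy)-5-[3-(4-(benzyloxy)-2-methoxyphenyl)-1-(4-hydroxyphenyl)propyl]phenyl}propan-1-one, via aryl trimethylsilyl ether 16 (not isolated)
Conditions: DDQ (1.05 equiv), toluene, 0 °C to rt; then K2CO3 (cat.), MeOH, rt
Reagents that add atoms: none
Why: Dehydrogenative aromatisation: DDQ abstracts hydride from the doubly allylic ring CH2 next to the silyloxy carbon and the oxygen-stabilised cyclohexadienyl cation loses a proton to give the arene; base-catalysed methanolysis then cleaves the labile aryl O–SiMe3 bond, and one equivalent of oxidant at 0 °C should leave C*–H and the benzyl ethers alone.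

Step 11
Reactants: 17 (R)-1-[4-(benzyloxy)phenyl]-3-{2,4-bis(benzyloxy)-5-[3-(4-(benzyloxy)-2-methoxyphenyl)-1-(4-hydroxyphenyl)propyl]phenyl}propan-1-one
Product: 18 (R)-3-{2,4-dihydroxy-5-[3-(4-hydroxy-2-methoxyphenyl)-1-(4-hydroxyphenyl)propyl]phenyl}-1-(4-hydroxyphenyl)propan-1-one
Conditions: H2 (1 atm), Pd/C (10 wt %), EtOAc/MeOH, rt
Reagents that add atoms: none
Why: Hydrogenolysis of four aryl benzyl ethers; the ketone is conjugated to a para-oxygenated ring and should resist reduction at 1 atm, as is usual for dihydrochalcones, and the diarylmethine C–H is not affected.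

## Compound list

1 | 5-bromo-2,4-dihydroxybenzaldehyde | O=Cc1cc(Br)c(O)cc1O | starting material
2 | 2,4-bis(benzyloxy)-5-bromobenzaldehyde | O=Cc1cc(Br)c(OCc2ccccc2)cc1OCc1ccccc1 | intermediate
3 | 1-(4-hydroxy-2-methoxyphenyl)ethanone | COc1cc(O)ccc1C(C)=O | starting material
4 | 1-[4-(benzyloxy)-2-methoxyphenyl]ethanone | COc1cc(OCc2ccccc2)ccc1C(C)=O | intermediate
5 | (E)-1-[4-(benzyloxy)-2-methoxyphenyl]-3-[2,4-bis(benzyloxy)-5-bromophenyl]prop-2-en-1-one | COc1cc(OCc2ccccc2)ccc1C(=O)/C=C/c1cc(Br)c(OCc2ccccc2)cc1OCc1ccccc1 | intermediate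
6 | (triisopropylsilyl)acetylene | C#C[Si](C(C)C)(C(C)C)C(C)C | starting material
7 | (S)-1-[4-(benzyloxy)-2-methoxyphenyl]-3-[2,4-bis(benzyloxy)-5-bromophenyl]-5-(triisopropylsilyl)pent-4-yn-1-one | COc1cc(OCc2ccccc2)ccc1C(=O)C[C@H](C#C[Si](C(C)C)(C(C)C)C(C)C)c1cc(Br)c(OCc2ccccc2)cc1OCc1ccccc1 | intermediate
8 | (S)-{3-[2,4-bis(benzyloxy)-5-bromophenyl]-5-[4-(benzyloxy)-2-methoxyphenyl]pent-1-yn-1-yl}triisopropylsilane | COc1cc(OCc2ccccc2)ccc1CC[C@H](C#C[Si](C(C)C)(C(C)C)C(C)C)c1cc(Br)c(OCc2ccccc2)cc1OCc1ccccc1 | intermediate
9 | 4-(benzyloxy)benzaldehyde | O=Cc1ccc(OCc2ccccc2)cc1 | starting material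
10 | vinylmagnesium bromide | C=C[Mg]Br | starting material
11 | 1-[4-(benzyloxy)phenyl]prop-2-en-1-ol (racemic) | C=CC(O)c1ccc(OCc2ccccc2)cc1 | intermediate
12 | (S)-1-[4-(benzyloxy)phenyl]-3-{2,4-bis(benzyloxy)-5-[5-(4-(benzyloxy)-2-methoxyphenyl)-1-(triisopropylsilyl)pent-1-yn-3-yl]phenyl}propan-1-one | COc1cc(OCc2ccccc2)ccc1CC[C@H](C#C[Si](C(C)C)(C(C)C)C(C)C)c1cc(CCC(=O)c2ccc(OCc3ccccc3)cc2)c(OCc2ccccc2)cc1OCc1ccccc1 | intermediate
13 | (R)-1-[4-(benzyloxy)phenyl]-3-{2,4-bis(benzyloxy)-5-[5-(4-(benzyloxy)-2-methoxyphenyl)pent-1-yn-3-yl]phenyl}propan-1-one | COc1cc(OCc2ccccc2)ccc1CC[C@H](C#C)c1cc(CCC(=O)c2ccc(OCc3ccccc3)cc2)c(OCc2ccccc2)cc1OCc1ccccc1 | intermediate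
14 | 2-(trimethylsilyloxy)buta-1,3-diene | C=CC(=C)O[Si](C)(C)C | starting material
15 | (R)-1-[4-(benzyloxy)phenyl]-3-{2,4-bis(benzyloxy)-5-[3-(4-(benzyloxy)-2-methoxyphenyl)-1-(4-(trimethylsilyloxy)cyclohexa-1,4-dien-1-yl)propyl]phenyl}propan-1-one | COc1cc(OCc2ccccc2)ccc1CC[C@H](C1=CCC(O[Si](C)(C)C)=CC1)c1cc(CCC(=O)c2ccc(OCc3ccccc3)cc2)c(OCc2ccccc2)cc1OCc1ccccc1 | intermediate
16 | (R)-1-[4-(benzyloxy)phenyl]-3-{2,4-bis(benzyloxy)-5-[3-(4-(benzyloxy)-2-methoxyphenyl)-1-(4-(trimethylsilyloxy)phenyl)propyl]phenyl}propan-1-one | COc1cc(OCc2ccccc2)ccc1CC[C@H](c1ccc(O[Si](C)(C)C)cc1)c1cc(CCC(=O)c2ccc(OCc3ccccc3)cc2)c(OCc2ccccc2)cc1OCc1ccccc1 | intermediate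
17 | (R)-1-[4-(benzyloxy)phenyl]-3-{2,4-bis(benzyloxy)-5-[3-(4-(benzyloxy)-2-methoxyphenyl)-1-(4-hydroxyphenyl)propyl]phenyl}propan-1-one | COc1cc(OCc2ccccc2)ccc1CC[C@H](c1ccc(O)cc1)c1cc(CCC(=O)c2ccc(OCc3ccccc3)cc2)c(OCc2ccccc2)cc1OCc1ccccc1 | intermediate
18 | (R)-3-{2,4-dihydroxy-5-[3-(4-hydroxy-2-methoxyphenyl)-1-(4-hydroxyphenyl)propyl]phenyl}-1-(4-hydroxyphenyl)propan-1-one | COc1cc(O)ccc1CC[C@H](c1ccc(O)cc1)c1cc(CCC(=O)c2ccc(O)cc2)c(O)cc1O | target

## Step count and least certain steps

Total step count: 11. Longest linear sequence: 9 steps (steps 1, 3, 4, 5, 7, 8, 9, 10, 11); steps 2 and 6 make the side fragments.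

**Step 9 (key step).** The most likely failures are incomplete regiocontrol, with the silyloxy carbon ending meta to C*, and slow cycloaddition. The branched, bulky propargylic substituent may slow the reaction enough for alkyne cyclotrimerisation to compete, and the many ether oxygens may tie up the zinc Lewis acid. Fallback: ring A is brought in intact and the alkyne is given up. Setting out from chalcone 5, a Hayashi–Miyaura conjugate arylation with [4-(benzyloxy)phenyl]boronic acid (Rh(acac)(C2H4)2, BINAP enantiomer chosen for Si-face delivery, dioxane/water, 100 °C) should give (R)-1-[4-(benzyloxy)-2-methoxyphenyl]-3-[4-(benzyloxy)phenyl]-3-[2,4-bis(benzyloxy)-5-bromophenyl]propan-1-one F1. Ionic hydrogenation as in step 5 should give (R)-1,5-bis(benzyloxy)-2-{1-[4-(benzyloxy)phenyl]-3-[4-(benzyloxy)-2-methoxyphenyl]propyl}-4-bromobenzene F2. A Heck reaction with 11 as in step 7 should give (R)-1-[4-(benzyloxy)phenyl]-3-{2,4-bis(benzyloxy)-5-[1-(4-(benzyloxy)phenyl)-3-(4-(benzyloxy)-2-methoxyphenyl)propyl]phenyl}propan-1-one F3. Hydrogenolysis as in step 11 then returns to the route at 18. The price is that the catalyst must distinguish two similar aryl groups at C*.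

**Step 4.** Conversion or facial selectivity may be poor, because the acceptor is a β-aryl enone with ortho-alkoxy groups on both rings, and alkyne dimerisation may then take over. Fallback: the acceptor is changed to a less hindered enal and ring C is added afterwards. Setting out from 2, a Wittig reaction with (triphenylphosphoranylidene)acetaldehyde (toluene, 80 °C) should give (E)-3-[2,4-bis(benzyloxy)-5-bromophenyl]prop-2-enal F4. Rhodium-catalysed conjugate alkynylation with 6 (same catalyst, MeOH, 40 °C) should give (S)-3-[2,4-bis(benzyloxy)-5-bromophenyl]-5-(triisopropylsilyl)pent-4-ynal F5. Benzylation of 4-bromo-3-methoxyphenol gives 4-(benzyloxy)-1-bromo-2-methoxybenzene F6, which is converted with Mg into its Grignard reagent and added to F5 at −78 °C. This should give (3S)-1-[4-(benzyloxy)-2-methoxyphenyl]-3-[2,4-bis(benzyloxy)-5-bromophenyl]-5-(triisopropylsilyl)pent-4-yn-1-ol F7 as a mixture of carbinol epimers. Et3SiH and CF3CO2H in CH2Cl2 at −20 °C remove the hydroxyl and return to the route at 8.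

**Step 5.** The first hydride transfer to a strongly stabilised, weakly electrophilic protonated ketone may be slow. Prolonged acid exposure could then cause loss or migration of benzyl groups, or cyclisation of the carbonyl oxygen onto the alkyne. Fallback: a deoxygenation that passes through no cation. Setting out from 7, condensation with tosylhydrazine (EtOH, cat. AcOH, reflux) should give the tosylhydrazone of 7, N'-{(3S)-1-[4-(benzyloxy)-2-methoxyphenyl]-3-[2,4-bis(benzyloxy)-5-bromophenyl]-5-(triisopropylsilyl)pent-4-yn-1-ylidene}-4-methylbenzenesulfonohydrazide F8. A Caglioti-type reduction with catecholborane (CHCl3, 0 °C to rt), then NaOAc trihydrate at reflux, expels sulfinate and dinitrogen and returns to the route at 8.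

**Step 7.** Oxidative addition into the electron-rich, ortho-alkoxy aryl bromide may be sluggish. β-Hydride elimination may also go away from the carbinol, or palladium hydride may isomerise 11 to the propiophenone before it couples. Fallback: the arm is built by carbonyl chemistry. Setting out from 8, bromine–lithium exchange (n-BuLi, THF, −78 °C) gives the aryllithium {2,4-bis(benzyloxy)-5-[(3S)-5-(4-(benzyloxy)-2-methoxyphenyl)-1-(triisopropylsilyl)pent-1-yn-3-yl]phenyl}lithium F9. Quenching with DMF should give (S)-2,4-bis(benzyloxy)-5-{5-[4-(benzyloxy)-2-methoxyphenyl]-1-(triisopropylsilyl)pent-1-yn-3-yl}benzaldehyde F10. Claisen–Schmidt condensation with 1-[4-(benzyloxy)phenyl]ethanone (KOH, EtOH/THF) should give (S,E)-1-[4-(benzyloxy)phenyl]-3-{2,4-bis(benzyloxy)-5-[5-(4-(benzyloxy)-2-methoxyphenyl)-1-(triisopropylsilyl)pent-1-yn-3-yl]phenyl}prop-2-en-1-one F11. Conjugate reduction with [(Ph3P)CuH]6 in wet toluene, which spares the hindered silyl alkyne, returns to the route at 12.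

**Step 10.** The oxidant may also abstract hydride from C*–H, which is benzylic to the very electron-rich ring B, leading to erosion of configuration or over-oxidation. The silyl enol ether may also hydrolyse before it is oxidised. Fallback: the hydrolysis is made deliberate and the aromatisation is done without a hydride-abstracting quinone. Setting out from 15, 1 M HCl in THF at 0 °C should give (R)-4-{1-[2,4-bis(benzyloxy)-5-(3-(4-(benzyloxy)phenyl)-3-oxopropyl)phenyl]-3-[4-(benzyloxy)-2-methoxyphenyl]propyl}cyclohex-3-en-1-one F12. Aerobic dehydrogenation with Pd(OCOCF3)2, 2-(dimethylamino)pyridine and TsOH under O2 in DMSO at 80 °C (divalent palladium enolate, β-hydride elimination, tautomerisation) returns to the route at 17.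

## Further compounds

F1 | step 9 | (R)-1-[4-(benzyloxy)-2-methoxyphenyl]-3-[4-(benzyloxy)phenyl]-3-[2,4-bis(benzyloxy)-5-bromophenyl]propan-1-one | COc1cc(OCc2ccccc2)ccc1C(=O)C[C@H](c1ccc(OCc2ccccc2)cc1)c1cc(Br)c(OCc2ccccc2)cc1OCc1ccccc1
F2 | step 9 | (R)-1,5-bis(benzyloxy)-2-{1-[4-(benzyloxy)phenyl]-3-[4-(benzyloxy)-2-methoxyphenyl]propyl}-4-bromobenzene | COc1cc(OCc2ccccc2)ccc1CC[C@H](c1ccc(OCc2ccccc2)cc1)c1cc(Br)c(OCc2ccccc2)cc1OCc1ccccc1
F3 | step 9 | (R)-1-[4-(benzyloxy)phenyl]-3-{2,4-bis(benzyloxy)-5-[1-(4-(benzyloxy)phenyl)-3-(4-(benzyloxy)-2-methoxyphenyl)propyl]phenyl}propan-1-one | COc1cc(OCc2ccccc2)ccc1CC[C@H](c1ccc(OCc2ccccc2)cc1)c1cc(CCC(=O)c2ccc(OCc3ccccc3)cc2)c(OCc2ccccc2)cc1OCc1ccccc1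
F4 | step 4 | (E)-3-[2,4-bis(benzyloxy)-5-bromophenyl]prop-2-enal | O=C/C=C/c1cc(Br)c(OCc2ccccc2)cc1OCc1ccccc1
F5 | step 4 | (S)-3-[2,4-bis(benzyloxy)-5-bromophenyl]-5-(triisopropylsilyl)pent-4-ynal | O=CC[C@H](C#C[Si](C(C)C)(C(C)C)C(C)C)c1cc(Br)c(OCc2ccccc2)cc1OCc1ccccc1
F6 | step 4 | 4-(benzyloxy)-1-bromo-2-methoxybenzene | COc1cc(OCc2ccccc2)ccc1Br
F7 | step 4 | (3S)-1-[4-(benzyloxy)-2-methoxyphenyl]-3-[2,4-bis(benzyloxy)-5-bromophenyl]-5-(triisopropylsilyl)pent-4-yn-1-ol (carbinol epimers) | COc1cc(OCc2ccccc2)ccc1C(O)C[C@H](C#C[Si](C(C)C)(C(C)C)C(C)C)c1cc(Br)c(OCc2ccccc2)cc1OCc1ccccc1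
F8 | step 5 | N'-{(3S)-1-[4-(benzyloxy)-2-methoxyphenyl]-3-[2,4-bis(benzyloxy)-5-bromophenyl]-5-(triisopropylsilyl)pent-4-yn-1-ylidene}-4-methylbenzenesulfonohydrazide | COc1cc(OCc2ccccc2)ccc1C(=NNS(=O)(=O)c1ccc(C)cc1)C[C@H](C#C[Si](C(C)C)(C(C)C)C(C)C)c1cc(Br)c(OCc2ccccc2)cc1OCc1ccccc1
F9 | step 7 | {2,4-bis(benzyloxy)-5-[(3S)-5-(4-(benzyloxy)-2-methoxyphenyl)-1-(triisopropylsilyl)pent-1-yn-3-yl]phenyl}lithium | COc1cc(OCc2ccccc2)ccc1CC[C@H](C#C[Si](C(C)C)(C(C)C)C(C)C)c1cc([Li])c(OCc2ccccc2)cc1OCc1ccccc1
F10 | step 7 | (S)-2,4-bis(benzyloxy)-5-{5-[4-(benzyloxy)-2-methoxyphenyl]-1-(triisopropylsilyl)pent-1-yn-3-yl}benzaldehyde | COc1cc(OCc2ccccc2)ccc1CC[C@H](C#C[Si](C(C)C)(C(C)C)C(C)C)c1cc(C=O)c(OCc2ccccc2)cc1OCc1ccccc1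
F11 | step 7 | (S,E)-1-[4-(benzyloxy)phenyl]-3-{2,4-bis(benzyloxy)-5-[5-(4-(benzyloxy)-2-methoxyphenyl)-1-(triisopropylsilyl)pent-1-yn-3-yl]phenyl}prop-2-en-1-one | COc1cc(OCc2ccccc2)ccc1CC[C@H](C#C[Si](C(C)C)(C(C)C)C(C)C)c1cc(/C=C/C(=O)c2ccc(OCc3ccccc3)cc2)c(OCc2ccccc2)cc1OCc1ccccc1
F12 | step 10 | (R)-4-{1-[2,4-bis(benzyloxy)-5-(3-(4-(benzyloxy)phenyl)-3-oxopropyl)phenyl]-3-[4-(benzyloxy)-2-methoxyphenyl]propyl}cyclohex-3-en-1-one | COc1cc(OCc2ccccc2)ccc1CC[C@H](C1=CCC(=O)CC1)c1cc(CCC(=O)c2ccc(OCc3ccccc3)cc2)c(OCc2ccccc2)cc1OCc1ccccc1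
A1 | alternative 1 | 5-(benzyloxy)-2-{1-[4-(benzyloxy)phenyl]ethenyl}-4-{2-[2-(4-(benzyloxy)phenyl)-1,3-dioxolan-2-yl]ethyl}benzaldehyde | O=Cc1cc(OCc2ccccc2)c(CCC2(c3ccc(OCc4ccccc4)cc3)OCCO2)cc1C(=C)c1ccc(OCc2ccccc2)cc1
A2 | alternative 1 | (R)-6-(benzyloxy)-3-[4-(benzyloxy)phenyl]-5-{2-[2-(4-(benzyloxy)phenyl)-1,3-dioxolan-2-yl]ethyl}-2,3-dihydro-1H-inden-1-one | O=C1C[C@H](c2ccc(OCc3ccccc3)cc2)c2cc(CCC3(c4ccc(OCc5ccccc5)cc4)OCCO3)c(OCc3ccccc3)cc21
A3 | alternative 1 | (R)-7-(benzyloxy)-4-[4-(benzyloxy)phenyl]-6-{2-[2-(4-(benzyloxy)phenyl)-1,3-dioxolan-2-yl]ethyl}chroman-2-one | O=C1C[C@H](c2ccc(OCc3ccccc3)cc2)c2cc(CCC3(c4ccc(OCc5ccccc5)cc4)OCCO3)c(OCc3ccccc3)cc2O1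
A4 | alternative 2 | 3,3-bis[4-(benzyloxy)phenyl]propanoic acid | O=C(O)CC(c1ccc(OCc2ccccc2)cc1)c1ccc(OCc2ccccc2)cc1
A5 | alternative 2 | (R)-7-(benzyloxy)-4-[4-(benzyloxy)phenyl]chroman-2-one | O=C1C[C@H](c2ccc(OCc3ccccc3)cc2)c2ccc(OCc3ccccc3)cc2O1
A6 | alternative 3 | 2-(2-{2,4-bis(benzyloxy)-5-[(E)-2-bromoethenyl]phenyl}ethyl)-2-[4-(benzyloxy)phenyl]-1,3-dioxolane | Br/C=C/c1cc(CCC2(c3ccc(OCc4ccccc4)cc3)OCCO2)c(OCc2ccccc2)cc1OCc1ccccc1
A7 | alternative 3 | 2-[4-(benzyloxy)-2-methoxybenzyl]-4,4,5,5-tetramethyl-1,3,2-dioxaborolane | COc1cc(OCc2ccccc2)ccc1CB1OC(C)(C)C(C)(C)O1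
A8 | alternative 3 | 4-(benzyloxy)phenyl trifluoromethanesulfonate | O=S(=O)(Oc1ccc(OCc2ccccc2)cc1)C(F)(F)F
A9 | alternative 3 | 2-{(1R,2R)-1-[4-(benzyloxy)phenyl]-3-[4-(benzyloxy)-2-methoxyphenyl]-1-[2,4-bis(benzyloxy)-5-(2-(2-(4-(benzyloxy)phenyl)-1,3-dioxolan-2-yl)ethyl)phenyl]propan-2-yl}-4,4,5,5-tetramethyl-1,3,2-dioxaborolane | COc1cc(OCc2ccccc2)ccc1C[C@@H](B1OC(C)(C)C(C)(C)O1)[C@H](c1ccc(OCc2ccccc2)cc1)c1cc(CCC2(c3ccc(OCc4ccccc4)cc3)OCCO2)c(OCc2ccccc2)cc1OCc1ccccc1
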